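## The problem

Target 28 is a hexasubstituted benzene (ring A) joined through one methine carbon, C7, to C2' of an enolised 4,4,6,6-tetramethylcyclohexane-1,3,5-trione (ring B). Ring A carries C7 at C1, hydroxyls at C2, C4 and C6, a methyl at C3 and a 3-phenylpropanoyl group at C5. C7 also bears an isobutyl group and is the only stereocentre, so nothing in the molecule can relay configuration to it; it has to be set absolutely. It is also fragile: it sits between an electron-rich phenol ring and the central carbon of a vinylogous acid, so acid, Lewis acid or hot base can break the C7–C1 or C7–C2' bond reversibly (retro-Friedel–Crafts or retro-Michael through a quinone methide) and racemise it. A free phenol ortho to C7 and the ring B enol can also lose water under acid to give a xanthenedione, which rules out harsh acidic steps once both rings are present. The triketone is a strong carbon acid, the aryl ketone is enolisable, and the polyphenoxide of a fully substituted phloroglucinol is prone to C-alkylation and air oxidation. The feature that opens a short route to ring A is its alternation of oxygen (C2, C4, C6) and carbon (C1, C3, C5) substituents: this is the pattern formed when the C=O and C–OR carbons of a 3-alkoxycyclobutenone combine with the oxygen-bearing carbon of a siloxyalkyne, and C7 can sit on the sp3 carbon of the cyclobutenone, outside every bond that is made.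

## Retrosynthesis

**28 from 27.** The three O–benzyl bonds are cut last. Hydrogenolysis is neutral, so the completed skeleton never meets the acid that would cyclodehydrate it or ionise C7. Tribenzyl ether 27 is as complex as 28; the forward step must only leave the chelated aryl ketone and the enol untouched.

**27 from 26, and 26 from 22 and 23.** Ring B is opened at C2'–C3' (Dieckmann closure) and then at C1'–C6' (acylation of the enolate of keto ester 23 by the acid chloride 24 of acid 22). The alternative cut at C7–C2' would require a ring B nucleophile to be joined to a benzylic cation or quinone methide, which is planar at C7 and gives racemate. In the chosen cut the C7–C2' bond is never made: it is the C7–CH2 bond of 22. The precursor 22 is a simple arylhexanoic acid and 23 is a commodity keto ester. The forward steps must achieve C-acylation at a tetrasubstituted enolate carbon and ring closure through carbon, in the presence of an aryl ketone that is already in place.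

**22 from 21, 21 from 19, 19 from 16 and 17.** These are functional-group and protecting-group changes, plus the C5–acyl bond. The acyl group is introduced on lactone 16 with acid chloride 17, and the silyl and ethyl ethers left by the annulation are cleaved in the same operation. At that stage C7 carries only a CH2–C=O arm and cannot ionise. Acylation after ring B would expose the acid-sensitive skeleton to a Lewis acid. Lactone 19 is then opened and benzylated to 21, whose ethers survive enolate chemistry and leave under hydrogen. The forward steps need acylation at the one free, doubly ortho-oxygenated ring carbon and O- rather than C-benzylation.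

**16 from 15.** The lactone C–O bond is cut. The phenol of 15 lies ortho to a propanoate chain, so closure to the dihydrocoumarin is favourable. The lactone masks phenol and carboxyl together for the Lewis-acid step.

**15 from 6 and 10 (key disconnection).** Ring A is cut at C2–C3 and C4–C5, with C1–C2 re-formed in the closure. This gives 3-ethoxycyclobutenone 6, which carries the whole C7 side chain, and siloxyalkyne 10. Stepwise substitution of a phloroglucinol would need three regiocontrolled C–C bond formations on a crowded ring and an asymmetric benzylic bond. The cut instead delivers the whole oxygen/carbon alternation regiospecifically in a neutral, pericyclic step, and leaves one ring CH for the acyl group. The precursors are a four-membered ring and a three-carbon alkyne. The forward reaction must show regiocontrol in the ketene–alkyne union and leave the ester and C7 untouched.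

**6 from 2 and 3; 10 from 7.** The cyclobutenone is cut across its two ring bonds to the ketene 5 of hemiester 2 (through acid chloride 4) and ethoxyacetylene 3. Alkyne 10 comes from propyne 7 by oxidation of its acetylide and O-silylation.

**2 from 1.** The two carboxyl arms of 2 are enantiotopic in anhydride 1. Catalytic enantioselective methanolysis therefore sets C7 in the first step from a commercial prochiral compound and differentiates the arm that becomes ring A from the arm that becomes ring B.

## Roads not taken

**Alternative 1: three-component conjunctive coupling at C7.** The cut is the ring A–C7 bond together with the CH2–alkenyl bond of the isobutyl chain. Forward, aryllithium A1 adds to vinylboronate A2 to give an ate complex. A chiral palladium catalyst and alkenyl triflate A3 then trigger a 1,2-aryl shift from boron to carbon and deliver boronate A4 with C7 set by the ligand.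
- Merits: the stereocentre is made catalytically and convergently from three simple components, and ring A is taken intact from a symmetric trioxygenated toluene.
- Weak points: the migrating aryl group is 2,6-dioxygenated and hindered. More seriously, A4 has no ring B. The C–B bond at a crowded, ionisable benzylic centre must become the C7–C2' bond with full stereochemical fidelity, and a 1,3,5-trione offers no direct coupling partner. It would take a second arylation followed by dearomatisation, or a homologation and then the same ring B construction as in the chosen route. Alkene reduction and acylation also remain.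
- Comparison: in creating C7 this road equals the chosen one in expected selectivity and is better in convergence. Against that, the chosen plan sets C7 in step 1 and never makes or breaks a bond at C7 afterwards, whereas here the hardest bond at C7 is still ahead after the key step.

**Alternative 2: ring expansion of a cyclobutanedione by a dihydrocoumarin enolate.** The cut is two ring B bonds, from the lactone α-carbon to one ring carbonyl and from the lactone carbonyl to a CMe2 carbon. Forward, the enolate of lactone A5 adds to dione A6, the strained alkoxide opens, and the new ketone enolate closes on the lactone carbonyl. This expels the ring A phenoxide and gives A7.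
- Merits: ring B forms in one operation from a commodity diketone, driven by strain, and no protecting group is needed at the phenol.
- Weak points: the first addition is to a tetrasubstituted ketone, the aryl ester enolate can eliminate to a ketene, and closure through carbon rather than oxygen is not assured. Enantioenriched A5 must first be made, which is a separate asymmetric problem on a hindered coumarin. The acyl group must then be introduced by Friedel–Crafts chemistry on A7, where a free phenol ortho to C7 and the ring B enol invite cyclodehydration and C7 cleavage.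
- Comparison: for ring B this road is shorter (one step against steps 8 to 10) and it uses the same kind of dihydrocoumarin that the chosen route passes through (16, 19, 20). The chosen plan offers a ring B assembly from known reaction types, acylation before ring B exists, and C7 from an established desymmetrisation.

**Alternative 3: biomimetic dearomative tetra-C-methylation.** The cut is the four C–CH3 bonds of ring B. Forward, diarylmethine A8 carries a protected acylated ring and a free 2,4,6-trihydroxyphenyl ring on C7. A methyl halide and methoxide base methylate the free ring four times at carbon and dearomatise it to ring B, giving A9.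
- Merits: it follows the likely biosynthesis, needs no ring-closing step for ring B, and is the shortest on paper if A8 is in hand.
- Weak points: the ring carbon that bears C7 is alkyl- rather than acyl-substituted and can take a fifth methyl group. O-methylation and methylation α to the aryl ketone compete. A8 itself must be a single enantiomer although its two aryl groups are electronically almost identical and either can ionise the C7–aryl bond. The acetal removal that follows needs acid on the complete skeleton.
- Comparison: this road is better in step count and in using two simple phloroglucinol units. The chosen plan is longer, but it has a defined source of C7 configuration and no step in which C7 sits between two freely ionising rings.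

Key step: step 4

Assumption: (DHQD)2AQN is taken to give the (S)-hemiester 2; if the first batch shows the opposite sense, its pseudo-enantiomer (DHQ)2AQN is used instead and nothing else changes.

Remark on locants: ring A is numbered C1 (bears C7), C2 (O), C3 (methyl), C4 (O), C5 (acyl), C6 (O) throughout; in the lactones the same atoms are C4a, C8a, C8, C7, C6, C5.

## Route

Step 1
Reactants: 1 3-isobutylglutaric anhydride
Product: 2 (3S)-3-(2-methoxy-2-oxoethyl)-5-methylhexanoic acid
Conditions: (DHQD)2AQN (10 mol %), MeOH (10 equiv), Et2O, −40 °C; aq. HCl wash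
Reagents that add atoms: methanol, CO
Why: Cinchona-alkaloid-catalysed enantioselective methanolysis (desymmetrisation) of a 3-substituted glutaric anhydride; the catalyst directs methanol to one of the two enantiotopic carbonyls and so sets C7. The enantiomeric purity can be raised by crystallising an amine salt of 2 if needed.

Step 2
Reactants: 2 (3S)-3-(2-methoxy-2-oxoethyl)-5-methylhexanoic acid; 3 ethoxyacetylene
Product: 6 methyl (3R)-3-[(1RS)-2-ethoxy-4-oxocyclobut-2-en-1-yl]-5-methylhexanoate, via acid chloride 4 (not isolated), via ketene 5 (not isolated)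
Conditions: (COCl)2, DMF (cat.), CH2Cl2, 0 °C to rt; evaporate; then slow addition to 3 (3 equiv), Et3N, Et2O, 0 °C to rt
Reagents that add atoms: none
Why: Dehydrochlorination gives the aldoketene, which is trapped in a ketene–alkoxyalkyne [2+2] cycloaddition; the ketene carbonyl carbon bonds to the unsubstituted alkyne carbon, giving the 3-ethoxy-4-alkyl cyclobutenone. C7 has no acidic hydrogen and is untouched; the new ring stereocentre is formed as both epimers and is erased in step 4.

Step 3
Reactants: 7 propyne
Product: 10 triisopropyl(prop-1-yn-1-yloxy)silane, via 1-propynyllithium 8 (not isolated), via lithium propynolate 9 (not isolated)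
Conditions: n-BuLi, THF, −78 °C; LiOOt-Bu (from t-BuOOH and LiN(SiMe3)2), −78 to 0 °C; then i-Pr3SiOTf, −78 °C to rt
Reagents that add atoms: tert-butyl hydroperoxide, CC(C)(C)OO; triisopropylsilyl trifluoromethanesulfonate, CC(C)[Si](C(C)C)(C(C)C)OS(=O)(=O)C(F)(F)F
Why: Oxidation of a lithium acetylide by lithium tert-butyl peroxide gives the ynolate, which is silylated on oxygen by the bulky silyl triflate; this is the standard preparation of triisopropylsiloxyalkynes.

Step 4
Reactants: 6 methyl (3R)-3-[(1RS)-2-ethoxy-4-oxocyclobut-2-en-1-yl]-5-methylhexanoate; 10 triisopropyl(prop-1-yn-1-yloxy)silane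
Product: 15 methyl (3R)-3-[6-ethoxy-2-hydroxy-3-methyl-4-(triisopropylsilyloxy)phenyl]-5-methylhexanoate, via vinylketene 11 (not isolated), via alkenylcyclobutenone 12 (not isolated), via dienylketene 13 (not isolated), via cyclohexadienone 14 (not isolated)
Conditions: 10 (1.3 equiv), toluene, 80 °C, then 110 °C
Reagents that add atoms: none
Why: Heating opens 6 by strain-releasing conrotatory 4π ring opening to vinylketene 11; the alkyl group should rotate outward, which keeps the C7 hydrogen away from the ketene and excludes a 1,5-hydrogen shift. The ketene C=C bond of 11 then undergoes a regiospecific [2+2] cycloaddition with 10, forming the C2–C3 and C4–C5 bonds of ring A and giving 12. Cyclobutenone 12 reopens to dienylketene 13, and a thermal disrotatory 6π electrocyclisation joins the ketene carbon (C2) to C1, closing ring A as dienone 14, which tautomerises to phenol 15. The closest known reaction type is the Danheiser benzannulation of cyclobutenones with trialkylsiloxyalkynes to resorcinol monosilyl ethers. No stereocentre is created: C7 is exocyclic, lies outside every bond that is reorganised and sees only a neutral medium, so the configuration from step 1 is carried through, while the ring stereocentre of 6 becomes sp2. The step needs regiocontrol in the ketene–alkyne union, which the polarised siloxyalkyne secures because its methyl-bearing carbon is the nucleophilic one and bonds to the ketene carbonyl carbon. It also needs one ring carbon left unsubstituted, which is C5, derived from the terminal carbon of 3.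

Step 5
Reactants: 15 methyl (3R)-3-[6-ethoxy-2-hydroxy-3-methyl-4-(triisopropylsilyloxy)phenyl]-5-methylhexanoate
Product: 16 (4R)-5-ethoxy-8-methyl-4-(2-methylpropyl)-7-(triisopropylsilyloxy)-3,4-dihydro-2H-chromen-2-one
Conditions: TsOH·H2O (5 mol %), toluene, 80 °C, 4 Å molecular sieves
Reagents that add atoms: none
Why: Acid-catalysed lactonisation of a 3-(2-hydroxyaryl)propanoate to the dihydrocoumarin, helped by the ortho substituents that hold the chain over the phenol; any 16 already formed in step 4 converges here. The lactone masks the phenol and the carboxyl group for the Lewis-acid step; the aryl silyl ether and C7 are not affected by catalytic acid.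

Step 6
Reactants: 16 (4R)-5-ethoxy-8-methyl-4-(2-methylpropyl)-7-(triisopropylsilyloxy)-3,4-dihydro-2H-chromen-2-one; 17 3-phenylpropanoyl chloride
Product: 19 (4R)-5,7-dihydroxy-8-methyl-4-(2-methylpropyl)-6-(3-phenylpropanoyl)-3,4-dihydro-2H-chromen-2-one, via aryl ketone 18 (not isolated)
Conditions: 17, AlCl3, CH2Cl2, 0 °C to rt; then BBr3, −78 to 0 °C; aq. work-up
Reagents that add atoms: none
Why: Friedel–Crafts acylation at the only unsubstituted ring carbon, which is activated by two ortho oxygens and the para lactone oxygen, gives 18; BBr3 then cleaves the ethyl and silyl ethers flanking the new carbonyl. At this stage the stereocentre is a benzylic CH next to a CH2–C=O arm and has no ionisation pathway at these temperatures; a regioisomeric lactone from acyl migration to the other ortho oxygen would converge at 21.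

Step 7
Reactants: 19 (4R)-5,7-dihydroxy-8-methyl-4-(2-methylpropyl)-6-(3-phenylpropanoyl)-3,4-dihydro-2H-chromen-2-one
Product: 21 methyl (3R)-5-methyl-3-[2,4,6-tris(benzyloxy)-3-methyl-5-(3-phenylpropanoyl)phenyl]hexanoate, via bis(benzyl ether) lactone 20 (not isolated)
Conditions: BnBr (4 equiv), K2CO3, DMF, 50 °C; then MeOH added, 50 °C
Reagents that add atoms: benzyl bromide, BrCc1ccccc1; methanol, CO
Why: Williamson O-benzylation of the two chelated phenols gives 20; carbonate in DMF forms the phenoxides one at a time, conditions under which O-alkylation dominates over C-alkylation. Methanol and carbonate then open the aryl lactone reversibly by transesterification, and benzylation of the freed, hindered phenoxide drains the equilibrium to 21.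

Step 8
Reactants: 21 methyl (3R)-5-methyl-3-[2,4,6-tris(benzyloxy)-3-methyl-5-(3-phenylpropanoyl)phenyl]hexanoate
Product: 22 (3R)-5-methyl-3-[2,4,6-tris(benzyloxy)-3-methyl-5-(3-phenylpropanoyl)phenyl]hexanoic acid
Conditions: LiOH, THF–MeOH–H2O, 40 °C; then 1 M HCl
Reagents that add atoms: lithium hydroxide, [Li+].[OH-]
Why: Saponification of an unhindered methyl ester; the benzyl ethers and the aryl ketone are stable to hydroxide and C7 bears no acidic hydrogen.

Step 9
Reactants: 22 (3R)-5-methyl-3-[2,4,6-tris(benzyloxy)-3-methyl-5-(3-phenylpropanoyl)phenyl]hexanoic acid; 23 methyl 2,2,4-trimethyl-3-oxopentanoate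
Product: 26 methyl (7R)-2,2,4,4,9-pentamethyl-3,5-dioxo-7-[2,4,6-tris(benzyloxy)-3-methyl-5-(3-phenylpropanoyl)phenyl]decanoate, via acid chloride 24 (not isolated), via lithium enolate 25 (not isolated)
Conditions: 22, (COCl)2, DMF (cat.), CH2Cl2, 0 °C, evaporate; 23, LiN(i-Pr)2, THF, −78 °C; enolate solution added to the acid chloride in THF, −78 °C
Reagents that add atoms: none
Why: C-acylation of a preformed lithium ketone enolate by an acid chloride, a standard route to 2,2-disubstituted 1,3-diketones; adding the enolate to the acid chloride at −78 °C keeps acylation ahead of proton transfer from the hindered aryl ketone or from the acid chloride. The new quaternary carbon is not stereogenic and C7 is not involved.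

Step 10
Reactants: 26 methyl (7R)-2,2,4,4,9-pentamethyl-3,5-dioxo-7-[2,4,6-tris(benzyloxy)-3-methyl-5-(3-phenylpropanoyl)phenyl]decanoate
Product: 27 3-hydroxy-4,4,6,6-tetramethyl-2-[(1S)-3-methyl-1-[2,4,6-tris(benzyloxy)-3-methyl-5-(3-phenylpropanoyl)phenyl]butyl]cyclohex-2-ene-1,5-dione
Conditions: LiN(i-Pr)2 (2.5 equiv), THF, −78 to 0 °C; then 1 M HCl
Reagents that add atoms: none
Why: Dieckmann condensation: the enolate at C6 attacks the methyl ester (6-exo-trig) to close ring B, and the acidic triketone is deprotonated at once, which makes the closure irreversible; the doubly ortho-substituted aryl ketone enolate formed alongside is a spectator. Any enol lactone formed through oxygen is reopened by the methoxide released, and C7 is not enolisable in the product enolate.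

Step 11
Reactants: 27 3-hydroxy-4,4,6,6-tetramethyl-2-[(1S)-3-methyl-1-[2,4,6-tris(benzyloxy)-3-methyl-5-(3-phenylpropanoyl)phenyl]butyl]cyclohex-2-ene-1,5-dione
Product: 28 3-hydroxy-4,4,6,6-tetramethyl-2-[(1S)-3-methyl-1-[2,4,6-trihydroxy-3-methyl-5-(3-phenylpropanoyl)phenyl]butyl]cyclohex-2-ene-1,5-dione
Conditions: H2 (1 atm), Pd/C (10 wt %), EtOAc, rt
Reagents that add atoms: none
Why: Hydrogenolysis of three aryl benzyl ethers under neutral conditions, which avoids the acid-promoted cyclodehydration and the reversible cleavage at C7; the chelated aryl ketone and the enolised triketone should not be reduced at atmospheric pressure.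

## Compound list

1 | 3-isobutylglutaric anhydride [4-(2-methylpropyl)oxane-2,6-dione] | CC(C)CC1CC(=O)OC(=O)C1 | starting material
2 | (3S)-3-(2-methoxy-2-oxoethyl)-5-methylhexanoic acid | OC(=O)C[C@H](CC(C)C)CC(=O)OC | intermediate
3 | ethoxyacetylene (ethoxyethyne) | CCOC#C | starting material
4 | methyl (3R)-3-(2-chloro-2-oxoethyl)-5-methylhexanoate | ClC(=O)C[C@H](CC(C)C)CC(=O)OC | intermediate (not isolated)
5 | methyl (3R)-5-methyl-3-(2-oxoethenyl)hexanoate | O=C=C[C@H](CC(C)C)CC(=O)OC | intermediate (not isolated)
6 | methyl (3R)-3-[(1RS)-2-ethoxy-4-oxocyclobut-2-en-1-yl]-5-methylhexanoate (both epimers at the ring carbon) | CCOC1=CC(=O)C1[C@H](CC(C)C)CC(=O)OC | intermediate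
7 | propyne | CC#C | starting material
8 | 1-propynyllithium | [Li]C#CC | intermediate (not isolated)
9 | lithium prop-1-yn-1-olate | CC#C[O-].[Li+] | intermediate (not isolated)
10 | triisopropyl(prop-1-yn-1-yloxy)silane | CC#CO[Si](C(C)C)(C(C)C)C(C)C | intermediate
11 | methyl (3R,4Z)-5-ethoxy-3-(2-methylpropyl)-7-oxohepta-4,6-dienoate | O=C=C/C(OCC)=C/[C@H](CC(C)C)CC(=O)OC | intermediate (not isolated)
12 | methyl (3R,4Z)-5-ethoxy-3-(2-methylpropyl)-5-[3-methyl-4-oxo-2-(triisopropylsilyloxy)cyclobut-2-en-1-yl]pent-4-enoate | O=C1C(C)=C(O[Si](C(C)C)(C(C)C)C(C)C)C1/C(OCC)=C/[C@H](CC(C)C)CC(=O)OC | intermediate (not isolated)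
13 | methyl (3R,4Z,6E)-5-ethoxy-8-methyl-3-(2-methylpropyl)-9-oxo-7-(triisopropylsilyloxy)nona-4,6,8-trienoate | O=C=C(C)/C(O[Si](C(C)C)(C(C)C)C(C)C)=C\C(OCC)=C\[C@H](CC(C)C)CC(=O)OC | intermediate (not isolated)
14 | methyl (3R)-3-[(1RS)-6-ethoxy-3-methyl-2-oxo-4-(triisopropylsilyloxy)cyclohexa-3,5-dien-1-yl]-5-methylhexanoate | O=C1C(C)=C(O[Si](C(C)C)(C(C)C)C(C)C)C=C(OCC)C1[C@H](CC(C)C)CC(=O)OC | intermediate (not isolated)
15 | methyl (3R)-3-[6-ethoxy-2-hydroxy-3-methyl-4-(triisopropylsilyloxy)phenyl]-5-methylhexanoate | Cc1c(O[Si](C(C)C)(C(C)C)C(C)C)cc(OCC)c([C@H](CC(C)C)CC(=O)OC)c1O | intermediate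
16 | (4R)-5-ethoxy-8-methyl-4-(2-methylpropyl)-7-(triisopropylsilyloxy)-3,4-dihydro-2H-chromen-2-one | O=C1C[C@@H](CC(C)C)c2c(OCC)cc(O[Si](C(C)C)(C(C)C)C(C)C)c(C)c2O1 | intermediate
17 | 3-phenylpropanoyl chloride | O=C(Cl)CCc1ccccc1 | starting material
18 | (4R)-5-ethoxy-8-methyl-4-(2-methylpropyl)-6-(3-phenylpropanoyl)-7-(triisopropylsilyloxy)-3,4-dihydro-2H-chromen-2-one | O=C1C[C@@H](CC(C)C)c2c(OCC)c(C(=O)CCc3ccccc3)c(O[Si](C(C)C)(C(C)C)C(C)C)c(C)c2O1 | intermediate (not isolated)
19 | (4R)-5,7-dihydroxy-8-methyl-4-(2-methylpropyl)-6-(3-phenylpropanoyl)-3,4-dihydro-2H-chromen-2-one | O=C1C[C@@H](CC(C)C)c2c(O)c(C(=O)CCc3ccccc3)c(O)c(C)c2O1 | intermediate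
20 | (4R)-5,7-bis(benzyloxy)-8-methyl-4-(2-methylpropyl)-6-(3-phenylpropanoyl)-3,4-dihydro-2H-chromen-2-one | O=C1C[C@@H](CC(C)C)c2c(OCc3ccccc3)c(C(=O)CCc3ccccc3)c(OCc3ccccc3)c(C)c2O1 | intermediate (not isolated)
21 | methyl (3R)-5-methyl-3-[2,4,6-tris(benzyloxy)-3-methyl-5-(3-phenylpropanoyl)phenyl]hexanoate | Cc1c(OCc2ccccc2)c(C(=O)CCc2ccccc2)c(OCc2ccccc2)c([C@H](CC(C)C)CC(=O)OC)c1OCc1ccccc1 | intermediate
22 | (3R)-5-methyl-3-[2,4,6-tris(benzyloxy)-3-methyl-5-(3-phenylpropanoyl)phenyl]hexanoic acid | Cc1c(OCc2ccccc2)c(C(=O)CCc2ccccc2)c(OCc2ccccc2)c([C@H](CC(C)C)CC(=O)O)c1OCc1ccccc1 | intermediate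
23 | methyl 2,2,4-trimethyl-3-oxopentanoate | COC(=O)C(C)(C)C(=O)C(C)C | starting material
24 | (3R)-5-methyl-3-[2,4,6-tris(benzyloxy)-3-methyl-5-(3-phenylpropanoyl)phenyl]hexanoyl chloride | Cc1c(OCc2ccccc2)c(C(=O)CCc2ccccc2)c(OCc2ccccc2)c([C@H](CC(C)C)CC(=O)Cl)c1OCc1ccccc1 | intermediate (not isolated)
25 | lithium 5-methoxy-2,4,4-trimethyl-5-oxopent-2-en-3-olate | COC(=O)C(C)(C)C([O-])=C(C)C.[Li+] | intermediate (not isolated)
26 | methyl (7R)-2,2,4,4,9-pentamethyl-3,5-dioxo-7-[2,4,6-tris(benzyloxy)-3-methyl-5-(3-phenylpropanoyl)phenyl]decanoate | Cc1c(OCc2ccccc2)c(C(=O)CCc2ccccc2)c(OCc2ccccc2)c([C@H](CC(C)C)CC(=O)C(C)(C)C(=O)C(C)(C)C(=O)OC)c1OCc1ccccc1 | intermediate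
27 | 3-hydroxy-4,4,6,6-tetramethyl-2-[(1S)-3-methyl-1-[2,4,6-tris(benzyloxy)-3-methyl-5-(3-phenylpropanoyl)phenyl]butyl]cyclohex-2-ene-1,5-dione | Cc1c(OCc2ccccc2)c(C(=O)CCc2ccccc2)c(OCc2ccccc2)c([C@H](CC(C)C)C2=C(O)C(C)(C)C(=O)C(C)(C)C2=O)c1OCc1ccccc1 | intermediate
28 | 3-hydroxy-4,4,6,6-tetramethyl-2-[(1S)-3-methyl-1-[2,4,6-trihydroxy-3-methyl-5-(3-phenylpropanoyl)phenyl]butyl]cyclohex-2-ene-1,5-dione | Cc1c(O)c(C(=O)CCc2ccccc2)c(O)c([C@H](CC(C)C)C2=C(O)C(C)(C)C(=O)C(C)(C)C2=O)c1O | target

## Step count and least certain steps

Total step count: 11. Longest linear sequence: 10 steps (steps 1, 2 and 4 to 11); step 3 is a one-step side branch.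

**Step 4 (key step).** The most likely failure is that vinylketene 11 is consumed by the phenol product or by itself (O-acylation, dimerisation) instead of by the alkyne. The donor-substituted cyclobutenone may also open so slowly that the siloxyalkyne degrades at the temperature required. Inward rotation of the alkyl group would open a 1,5-hydrogen shift from C7.
Fallback: the roles of the two alkynes are exchanged, setting out from acid chloride 4 and alkyne 10 and returning at 21.
- Ketene 5 (from 4 and Et3N) is trapped with 10 to give methyl (3R)-5-methyl-3-[(1RS)-3-methyl-4-oxo-2-(triisopropylsilyloxy)cyclobut-2-en-1-yl]hexanoate F1.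
- F1 is heated with an excess of the robust ketenophile 3 to give the differently protected phenol methyl (3R)-3-[4-ethoxy-6-hydroxy-3-methyl-2-(triisopropylsilyloxy)phenyl]-5-methylhexanoate F2.
- Lactonisation as in step 5 gives (4R)-7-ethoxy-6-methyl-4-(2-methylpropyl)-5-(triisopropylsilyloxy)-3,4-dihydro-2H-chromen-2-one F3.
- Acylation with 17 and ether cleavage as in step 6 give (4R)-5,7-dihydroxy-6-methyl-4-(2-methylpropyl)-8-(3-phenylpropanoyl)-3,4-dihydro-2H-chromen-2-one F4.
- The conditions of step 7 convert F4 into 21, because all three oxygens are benzylated there and the ring substituents alternate.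

**Step 9.** The most likely failure is acylation on the enolate oxygen, or proton transfer outrunning C–C bond formation at the tetrasubstituted carbon (ketene formation from 24, enolisation of the aryl ketone). An ortho benzyloxy oxygen may also close onto the acid chloride with loss of the benzyl group before the enolate is added.
Fallback: this sets out from 23 and 24 and returns at 26. Keto ester 23 is converted (LiN(i-Pr)2, Me3SiCl) into methyl 2,2,4-trimethyl-3-(trimethylsilyloxy)pent-3-enoate F5. F5 is acylated at carbon by 24 under a mild Lewis acid (ZnCl2, CH2Cl2, low temperature). This is a neutral, Mukaiyama-type acylation in which no basic enolate is present and the aryl ketone is not enolised.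

**Step 10.** The most likely failure is ring closure through the enolate oxygen to a six-membered enol lactone that does not revert under lithium conditions, or retro-Claisen cleavage of the non-enolisable 1,3-diketone by the methoxide released.
Fallback: the ester terminus is replaced by a nitrile, which can only be attacked productively at carbon; the sequence sets out from 24 and returns at 27.
- 2,2,4-Trimethyl-3-oxopentanenitrile F6 is made from lithiated isobutyronitrile and isobutyryl chloride.
- F6 is acylated as its lithium enolate by 24 to give (7R)-2,2,4,4,9-pentamethyl-3,5-dioxo-7-[2,4,6-tris(benzyloxy)-3-methyl-5-(3-phenylpropanoyl)phenyl]decanenitrile F7.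
- Thorpe–Ziegler cyclisation with base gives the enaminone 3-amino-4,4,6,6-tetramethyl-2-[(1S)-3-methyl-1-[2,4,6-tris(benzyloxy)-3-methyl-5-(3-phenylpropanoyl)phenyl]butyl]cyclohex-2-ene-1,5-dione F8.
- Mild aqueous acid hydrolyses F8 to 27.

**Step 6.** The most likely failure is that acylation at the crowded ring position lags behind Lewis-acid cleavage of the silyl ether, so that O-acylation and incomplete acyl migration give mixtures. Prolonged exposure to the Lewis acids could also erode configuration at C4 by reversible opening at the benzylic carbon.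
Fallback: the order is reversed, setting out from 16 and returning at 19. BBr3 first cleaves both ethers of 16 to give (4R)-5,7-dihydroxy-8-methyl-4-(2-methylpropyl)-3,4-dihydro-2H-chromen-2-one F9. The free resorcinol-type ring of F9 is then acylated ortho to its hydroxyls with 17 and TiCl4 at low temperature (phenoxide-directed C-acylation, with Fries migration of any O-acyl ester).

## Further compounds

F1 | step 4 | methyl (3R)-5-methyl-3-[(1RS)-3-methyl-4-oxo-2-(triisopropylsilyloxy)cyclobut-2-en-1-yl]hexanoate | O=C1C(C)=C(O[Si](C(C)C)(C(C)C)C(C)C)C1[C@H](CC(C)C)CC(=O)OC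
F2 | step 4 | methyl (3R)-3-[4-ethoxy-6-hydroxy-3-methyl-2-(triisopropylsilyloxy)phenyl]-5-methylhexanoate | Cc1c(OCC)cc(O)c([C@H](CC(C)C)CC(=O)OC)c1O[Si](C(C)C)(C(C)C)C(C)C
F3 | step 4 | (4R)-7-ethoxy-6-methyl-4-(2-methylpropyl)-5-(triisopropylsilyloxy)-3,4-dihydro-2H-chromen-2-one | O=C1C[C@@H](CC(C)C)c2c(O[Si](C(C)C)(C(C)C)C(C)C)c(C)c(OCC)cc2O1
F4 | step 4 | (4R)-5,7-dihydroxy-6-methyl-4-(2-methylpropyl)-8-(3-phenylpropanoyl)-3,4-dihydro-2H-chromen-2-one | O=C1C[C@@H](CC(C)C)c2c(O)c(C)c(O)c(C(=O)CCc3ccccc3)c2O1
F5 | step 9 | methyl 2,2,4-trimethyl-3-(trimethylsilyloxy)pent-3-enoate | COC(=O)C(C)(C)C(O[Si](C)(C)C)=C(C)C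
F6 | step 10 | 2,2,4-trimethyl-3-oxopentanenitrile | CC(C)C(=O)C(C)(C)C#N
F7 | step 10 | (7R)-2,2,4,4,9-pentamethyl-3,5-dioxo-7-[2,4,6-tris(benzyloxy)-3-methyl-5-(3-phenylpropanoyl)phenyl]decanenitrile | Cc1c(OCc2ccccc2)c(C(=O)CCc2ccccc2)c(OCc2ccccc2)c([C@H](CC(C)C)CC(=O)C(C)(C)C(=O)C(C)(C)C#N)c1OCc1ccccc1
F8 | step 10 | 3-amino-4,4,6,6-tetramethyl-2-[(1S)-3-methyl-1-[2,4,6-tris(benzyloxy)-3-methyl-5-(3-phenylpropanoyl)phenyl]butyl]cyclohex-2-ene-1,5-dione | Cc1c(OCc2ccccc2)c(C(=O)CCc2ccccc2)c(OCc2ccccc2)c([C@H](CC(C)C)C2=C(N)C(C)(C)C(=O)C(C)(C)C2=O)c1OCc1ccccc1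
F9 | step 6 | (4R)-5,7-dihydroxy-8-methyl-4-(2-methylpropyl)-3,4-dihydro-2H-chromen-2-one | O=C1C[C@@H](CC(C)C)c2c(O)cc(O)c(C)c2O1
A1 | alternative 1 | [3-methyl-2,4,6-tris(methoxymethoxy)phenyl]lithium | [Li]c1c(OCOC)cc(OCOC)c(C)c1OCOC
A2 | alternative 1 | 2-ethenyl-4,4,5,5-tetramethyl-1,3,2-dioxaborolane | C=CB1OC(C)(C)C(C)(C)O1
A3 | alternative 1 | prop-1-en-2-yl trifluoromethanesulfonate | CC(=C)OS(=O)(=O)C(F)(F)F
A4 | alternative 1 | 2-[(1S)-3-methyl-1-[3-methyl-2,4,6-tris(methoxymethoxy)phenyl]but-3-en-1-yl]-4,4,5,5-tetramethyl-1,3,2-dioxaborolane | Cc1c(OCOC)cc(OCOC)c([C@H](CC(C)=C)B2OC(C)(C)C(C)(C)O2)c1OCOC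
A5 | alternative 2 | (4R)-5,7-bis(benzyloxy)-6-methyl-4-(2-methylpropyl)-3,4-dihydro-2H-chromen-2-one | O=C1C[C@@H](CC(C)C)c2c(OCc3ccccc3)c(C)c(OCc3ccccc3)cc2O1
A6 | alternative 2 | 2,2,4,4-tetramethylcyclobutane-1,3-dione | CC1(C)C(=O)C(C)(C)C1=O
A7 | alternative 2 | 2-[(1S)-1-[2,4-bis(benzyloxy)-6-hydroxy-3-methylphenyl]-3-methylbutyl]-3-hydroxy-4,4,6,6-tetramethylcyclohex-2-ene-1,5-dione | Cc1c(OCc2ccccc2)cc(O)c([C@H](CC(C)C)C2=C(O)C(C)(C)C(=O)C(C)(C)C2=O)c1OCc1ccccc1
A8 | alternative 3 | 1-{3-methyl-2,4,6-tris(methoxymethoxy)-5-[3-methyl-1-(2,4,6-trihydroxyphenyl)butyl]phenyl}-3-phenylpropan-1-one, C7 arranged as in 28 | Cc1c(OCOC)c(C(=O)CCc2ccccc2)c(OCOC)c([C@H](CC(C)C)c2c(O)cc(O)cc2O)c1OCOC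
A9 | alternative 3 | 3-hydroxy-4,4,6,6-tetramethyl-2-[(1S)-3-methyl-1-[3-methyl-2,4,6-tris(methoxymethoxy)-5-(3-phenylpropanoyl)phenyl]butyl]cyclohex-2-ene-1,5-dione | Cc1c(OCOC)c(C(=O)CCc2ccccc2)c(OCOC)c([C@H](CC(C)C)C2=C(O)C(C)(C)C(=O)C(C)(C)C2=O)c1OCOC
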